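The target is cut at the methylene bridge that joins ring A (butanoylfilicinic acid) to C6 of the chromene, and the chromene at its C4a–C4 bond. The plan rests on one feature: the ring C oxygen O1 (on C8a) is the phenolic oxygen flanking the acylated carbon C8 of ring B, and in para-capped butanoylphloroglucinol the two such oxygens are equivalent. One is therefore etherified first, giving a 2-hydroxy-4-MOM-oxy-6-(1,1-dimethylpropargyloxy) butyrophenone with a single free carbon ortho to the ether. Gold-catalysed 6-endo hydroarylation then forms C4a–C4 and closes ring C in one operation, regiochemistry already locked. MOM removal, aminomethylation at C6 and quinone methide coupling with ring A finish the route.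

Key step: step 4

Remark: the target has no stereocentre; ring A is written as the enol tautomer of the target SMILES, and 11, 14 and 15 are each treated as one compound whatever their keto–enol form.

Step 1
Reactants: 1 phloroglucinol; 2 butanoyl chloride
Product: 3 1-(2,4,6-trihydroxyphenyl)butan-1-one
Conditions: AlCl3 (3 equiv), PhNO2, rt to 60 °C; then aq. HCl
Reagents that add atoms: butanoyl chloride (2), CCCC(Cl)=O
Why: Friedel–Crafts acylation of the very electron-rich triphenol should stop after one butanoyl group, because the aluminium-chelated aryl ketone that forms is strongly deactivated towards a second acylation.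

Step 2
Reactants: 3 1-(2,4,6-trihydroxyphenyl)butan-1-one; 4 chloromethyl methyl ether
Product: 5 1-[2,6-dihydroxy-4-(methoxymethoxy)phenyl]butan-1-one
Conditions: MOMCl (1.05 equiv), iPr2NEt, THF/CH2Cl2, 0 °C
Reagents that add atoms: chloromethyl methyl ether (4), COCCl
Why: Base-mediated O-alkylation (methoxymethyl protection) should take place at the 4-hydroxyl, the most acidic one and the only one that does not flank the ketone, when a single equivalent of the chloride is used at low temperature.

Step 3
Reactants: 5 1-[2,6-dihydroxy-4-(methoxymethoxy)phenyl]butan-1-one; 6 3-chloro-3-methylbut-1-yne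
Product: 7 1-[2-hydroxy-4-(methoxymethoxy)-6-(2-methylbut-3-yn-2-yloxy)phenyl]butan-1-one
Conditions: CuCl2·2H2O (1 mol %), DBU, MeCN, 0 °C
Reagents that add atoms: 3-chloro-3-methylbut-1-yne (6), CC(C)(Cl)C#C
Why: Copper-catalysed propargylic O-alkylation of a phenoxide (capture of a copper acetylide/allenylidene electrophile at its tertiary carbon) should etherify one of the two equivalent ortho hydroxyls, after which the remaining hydroxyl is locked in the hydrogen bond to the ketone and a second alkylation should be slow.

Step 4
Reactants: 7 1-[2-hydroxy-4-(methoxymethoxy)-6-(2-methylbut-3-yn-2-yloxy)phenyl]butan-1-one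
Product: 8 1-[7-hydroxy-5-(methoxymethoxy)-2,2-dimethyl-2H-chromen-8-yl]butan-1-one
Conditions: Ph3PAuNTf2 (3 mol %), CH2Cl2, rt
Reagents that add atoms: none
Why: The cationic monovalent gold centre of Ph3PAuNTf2 binds the terminal alkyne of 7 as a π-acid; the arene carbon ortho to the ether oxygen then attacks the terminal alkyne carbon in a Friedel–Crafts sense, and rearomatization followed by protodeauration of the vinylgold species releases the C3=C4 alkene and the catalyst while the O1–C2 ether bond stays intact. The closest known reaction type is the gold- or platinum-catalysed cycloisomerization (intramolecular hydroarylation) of aryl propargyl ethers to 2H-chromenes. Ring C is closed in the 6-endo-dig mode, which forms the C4a–C4 bond; the 5-exo-dig alternative would give a strained 3-methylene-2,3-dihydrobenzofuran and is not the normal course for such ethers, and the gem-dimethyl group presses the reacting ends together. No stereocentre is formed. The step needs site selectivity on the arene, and the substrate guarantees it because the second carbon ortho to the ether carries the butanoyl group, so only the 8-acyl chromene can arise, whether or not the MOM group survives traces of acid. The attacking carbon lies ortho to two oxygens and para to the free phenol and is therefore nucleophilic despite the ketone, and the hydrogen-bonded hydroxy ketone is a hard, poor ligand for the soft gold cation.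

Step 5
Reactants: 8 1-[7-hydroxy-5-(methoxymethoxy)-2,2-dimethyl-2H-chromen-8-yl]butan-1-one
Product: 9 1-(5,7-dihydroxy-2,2-dimethyl-2H-chromen-8-yl)butan-1-one
Conditions: HCl (1.25 M in MeOH), rt
Reagents that add atoms: none
Why: Acid-catalysed acetal exchange in anhydrous methanol cleaves the MOM ether and carries its CH2 unit away as dimethoxymethane, so that no free formaldehyde can bridge the nucleophilic C6, under conditions mild enough for the 2,2-dimethylchromene to survive.

Step 6
Reactants: 3 1-(2,4,6-trihydroxyphenyl)butan-1-one; 10 iodomethane
Product: 11 butanoylfilicinic acid (2-butanoyl-3,5-dihydroxy-6,6-dimethylcyclohexa-2,4-dien-1-one)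
Conditions: MeI (2.2 equiv), NaOMe, MeOH, 0 °C to rt
Reagents that add atoms: iodomethane (10), CI
Why: Dearomatizing C-methylation of the acylphloroglucinol anion (the classical route to acylfilicinic acids) should give the geminal dimethyl trione as the main methylation pattern with about two equivalents of iodomethane, since the methylated carbon of the monomethyl anion is alkylated again and the product then persists as a stabilized, weakly nucleophilic anion.

Step 7
Reactants: 9 1-(5,7-dihydroxy-2,2-dimethyl-2H-chromen-8-yl)butan-1-one; 12 N,N-dimethylmethyleneiminium iodide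
Product: 13 1-{6-[(dimethylamino)methyl]-5,7-dihydroxy-2,2-dimethyl-2H-chromen-8-yl}butan-1-one
Conditions: K2CO3, CH2Cl2, rt
Reagents that add atoms: N,N-dimethylmethyleneiminium iodide (12), C=[N+](C)C.[I-]
Why: Mannich aminomethylation with a preformed iminium salt is directed to C6, the only unsubstituted nuclear carbon of 9 and one flanked by two phenolic oxygens, and the absence of free formaldehyde should prevent formation of the symmetrical bis(chromenyl)methane.

Step 8
Reactants: 13 1-{6-[(dimethylamino)methyl]-5,7-dihydroxy-2,2-dimethyl-2H-chromen-8-yl}butan-1-one; 11 butanoylfilicinic acid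
Product: 15 target, via ortho-quinone methide 14 (not isolated)
Conditions: 11 (1.1 equiv), 1,4-dioxane, 90 °C
Reagents that add atoms: none
Why: Thermal loss of dimethylamine from the phenolic Mannich base, assisted by proton transfer from the acidic trione 11, generates the ortho-quinone methide 14, which is trapped in a Michael addition by the single nucleophilic ring carbon of 11 and rearomatizes, so that only the unsymmetrical ring A–CH2–ring B linkage can form because 14 alone carries the bridging carbon.

Compound list
1 | phloroglucinol (benzene-1,3,5-triol) | Oc1cc(O)cc(O)c1 | starting material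
2 | butanoyl chloride | CCCC(Cl)=O | starting material
3 | 1-(2,4,6-trihydroxyphenyl)butan-1-one | CCCC(=O)c1c(O)cc(O)cc1O | intermediate
4 | chloromethyl methyl ether | COCCl | starting material
5 | 1-[2,6-dihydroxy-4-(methoxymethoxy)phenyl]butan-1-one | CCCC(=O)c1c(O)cc(OCOC)cc1O | intermediate
6 | 3-chloro-3-methylbut-1-yne | CC(C)(Cl)C#C | starting material
7 | 1-[2-hydroxy-4-(methoxymethoxy)-6-(2-methylbut-3-yn-2-yloxy)phenyl]butan-1-one | CCCC(=O)c1c(O)cc(OCOC)cc1OC(C)(C)C#C | intermediate
8 | 1-[7-hydroxy-5-(methoxymethoxy)-2,2-dimethyl-2H-chromen-8-yl]butan-1-one | CCCC(=O)c1c(O)cc(OCOC)c2c1OC(C)(C)C=C2 | intermediate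
9 | 1-(5,7-dihydroxy-2,2-dimethyl-2H-chromen-8-yl)butan-1-one | CCCC(=O)c1c(O)cc(O)c2c1OC(C)(C)C=C2 | intermediate
10 | iodomethane | CI | starting material
11 | butanoylfilicinic acid, 2-butanoyl-3,5-dihydroxy-6,6-dimethylcyclohexa-2,4-dien-1-one | CCCC(=O)C1=C(O)C=C(O)C(C)(C)C1=O | intermediate
12 | N,N-dimethylmethyleneiminium iodide | C=[N+](C)C.[I-] | starting material
13 | 1-{6-[(dimethylamino)methyl]-5,7-dihydroxy-2,2-dimethyl-2H-chromen-8-yl}butan-1-one | CCCC(=O)c1c(O)c(CN(C)C)c(O)c2c1OC(C)(C)C=C2 | intermediate
14 | ortho-quinone methide, 8-butanoyl-7-hydroxy-2,2-dimethyl-6-methylidene-2H-chromen-5(6H)-one | CCCC(=O)C1=C(O)C(=C)C(=O)C2=C1OC(C)(C)C=C2 | intermediate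
15 | 2-butanoyl-4-[(8-butanoyl-5,7-dihydroxy-2,2-dimethyl-2H-chromen-6-yl)methyl]-3,5-dihydroxy-6,6-dimethylcyclohexa-2,4-dien-1-one | CCCC(=O)C1=C(O)C(Cc2c(O)c3c(c(C(=O)CCC)c2O)OC(C)(C)C=C3)=C(O)C(C)(C)C1=O | target

Total step count: 8.
Longest linear sequence: 7 steps (steps 1, 2, 3, 4, 5, 7, 8); ring A is made in a two-step branch (steps 1, 6) from the shared intermediate 3.

Steps most likely to fail (in route order):

Step 3. The hydrogen-bonded ortho phenoxide may react more slowly than the tertiary chloride is lost by base-induced elimination, or etherification may run on to the second hydroxyl. The fallback abandons the ether and builds ring C from 5 by condensation with 3-methylbut-2-enal under ethylenediammonium diacetate catalysis in refluxing toluene. Knoevenagel-type C-alkylation at one of the two equivalent free ring carbons and loss of water should give the ortho-quinone methide (6Z)-2-butanoyl-3-hydroxy-5-(methoxymethoxy)-6-(3-methylbut-2-en-1-ylidene)cyclohexa-2,4-dien-1-one F1 (not isolated). Its oxa-6π electrocyclization can only use the oxygen next to the ketone, because the other flanking oxygen is capped. This sets out from 5 and comes back to the route at 8, bypassing 7.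

Step 4. The Lewis-acidic gold cation may ionize the tertiary propargylic C–O bond and return the phenol, or be held by the chelating hydroxy ketone, before the 6-endo closure takes place. The fallback is a metal-free thermal cascade: heating 7 in N,N-diethylaniline at about 150 °C should trigger the aromatic propargyl Claisen rearrangement to the allenylphenol 1-[2,6-dihydroxy-4-(methoxymethoxy)-3-(3-methylbuta-1,2-dien-1-yl)phenyl]butan-1-one F2 (not isolated). A [1,5]-hydrogen shift then leads to the quinone methide F1 named above, and electrocyclization gives the same chromene. This sets out from 7 and comes back at 8.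

Step 8. Amine loss from 13 may be sluggish, or the quinone methide 14 may be consumed by recombination with dimethylamine or by self-condensation before the trione adds; prolonged heating with amine could also exchange the methylene bridge. The fallback reverses the roles of the two halves. Compound 11 is aminomethylated with bis(dimethylamino)methane in CH2Cl2 at rt to 2-butanoyl-4-[(dimethylamino)methyl]-3,5-dihydroxy-6,6-dimethylcyclohexa-2,4-dien-1-one F3, and this is warmed with 9 in 1,4-dioxane. Loss of dimethylamine should give the exo-methylene trione 2-butanoyl-3-hydroxy-6,6-dimethyl-4-methylidenecyclohex-2-ene-1,5-dione F4 (not isolated), a stronger Michael acceptor than 14, which alkylates C6 of 9 in a Friedel–Crafts-type conjugate addition. This sets out from 11 and 9 and comes back at 15.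

Further compounds
F1 | step 3 | (6Z)-2-butanoyl-3-hydroxy-5-(methoxymethoxy)-6-(3-methylbut-2-en-1-ylidene)cyclohexa-2,4-dien-1-one | CCCC(=O)C1=C(O)C=C(OCOC)/C(=C/C=C(C)C)C1=O
F2 | step 4 | 1-[2,6-dihydroxy-4-(methoxymethoxy)-3-(3-methylbuta-1,2-dien-1-yl)phenyl]butan-1-one | CCCC(=O)c1c(O)cc(OCOC)c(C=C=C(C)C)c1O
F3 | step 8 | 2-butanoyl-4-[(dimethylamino)methyl]-3,5-dihydroxy-6,6-dimethylcyclohexa-2,4-dien-1-one | CCCC(=O)C1=C(O)C(CN(C)C)=C(O)C(C)(C)C1=O
F4 | step 8 | 2-butanoyl-3-hydroxy-6,6-dimethyl-4-methylidenecyclohex-2-ene-1,5-dione | CCCC(=O)C1=C(O)C(=C)C(=O)C(C)(C)C1=O
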